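## The problem

Target 17 is a 2,5-diaryl-3,4-dimethyloxolane whose ring carries four contiguous stereocentres, (2S,3S,4R,5R). Each aryl group is trans to the methyl on the neighbouring carbon and the two methyls are cis, so the two aryl groups sit cis across the ring oxygen. C2 carries a plain 4-hydroxyphenyl group (ring B). C5 carries ring A, a 1,3,4-trisubstituted phenol bearing, ortho to its hydroxyl, a 1-(4-hydroxyphenyl)propan-2-yl chain that ends in ring C and holds a fifth, (R)-configured benzylic stereocentre. This side-chain centre is insulated from the oxolane by ring A and needs its own source of absolute configuration. Inside the ring, C5 can direct C4, both can direct C3, and C3/C4 can direct C2, so one defined ring centre suffices. The cis-dimethyl arrangement is the less stable one, so C3 must be set kinetically, whereas the aryl/methyl trans relationships at both ends are thermodynamically preferred. Both ring C–O bonds are para-oxygenated benzylic ethers that ionise under acid and can be hydrogenolysed, and the three phenols are oxidation-prone and need one protecting group removable without acid. The enabling feature is the C3–C4 bond: it joins two methyl-bearing carbons, C4 lies beside the oxygen-bearing benzylic C5, and C2 can pass through the acetal oxidation level. This is the atom pattern left when the radical of an α-bromoacetal of an aryl vinyl carbinol closes onto the vinyl group, the vinyl CH2 becoming the C4 methyl.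

## Retrosynthesis

**O–benzyl bonds (17 from 16).** All three phenols are masked as benzyl ethers in 16. Benzyl survives organolithium, radical and BF3 chemistry and is removed by neutral hydrogenolysis. Methyl or silyl ethers would need Lewis acid or fluoride next to the ionisable ring ethers. The forward step must cleave three aryl benzyl ethers faster than the two ring benzylic C–O bonds.

**C2–ring B bond (16 from 14 and 15).** Cutting the C2–aryl bond leads to the ethoxy acetal 14, an oxocarbenium precursor, and benzyl phenyl ether 15. The neighbouring option, adding an aryl metal to a lactone and reducing the hemiketal, would place the aryl cis to the C3 methyl and need a later epimerisation. Attack of an arene on the oxocarbenium ion places it trans directly. The forward reaction must be para-selective on 15, occur on the face opposite the two methyls, and leave C3 untouched.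

**C3–C4 bond (14 from 13), the key cut.** Breaking C3–C4 opens the ring and removes two stereocentres. Bromoacetal 13 is acyclic, and among its ring carbons only the carbinol carbon is defined. Cutting a C–O bond instead would require four contiguous stereocentres in an open chain. The forward step must close 5-exo and relay the carbinol configuration to C4 and C3.

**Acetal C–O and C–Br bonds (13 from 11 and 12).** The bromoacetal is a three-component adduct of carbinol 11, ethyl 1-propenyl ether 12 and a bromonium source. Both new centres are destroyed later (planar radical, ionised acetal), so nothing needs control.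

**Ring A–C5 bond and the carbinol centre (11 from 10; 10 from 7 and 8 through 9).** The (R)-carbinol 11 is taken from the epimer mixture 10 by kinetic resolution. This is chosen over catalytic asymmetric vinylation because a resolution can be driven to high enantiopurity in a predictable way, at the cost of half the material. Compound 10 comes from aryllithium 9 (from bromide 7) and acrolein 8 in one operation.

**Side-chain centre (7 from 6).** The stereocentre in 7 is written back to the two faces of the trisubstituted alkene 6. Asymmetric hydrogenation of a 1,2-diarylpropene is the shortest entry to a 1,2-diarylpropane and needs no auxiliary, but it demands geometrically pure 6.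

**Alkene 6 (from 3 and 4 through 5; 3 from 2; 2 from 1).** Cutting the alkene–ring C bond and the alkene–methyl bond leads to alkyne 3 and aryl iodide 4. Syn-carbometallation to alane 5 fixes the E geometry, which carbonyl olefination of the corresponding ketone would not do. Alkyne 3 comes from aldehyde 2 by one-carbon homologation, and 2 from 5-bromosalicylaldehyde 1 by benzylation.

## Roads not taken

**Alternative 1:** keteniminium [2+2], then oxygen insertion.
- **Cut:** C2–C3 and C4–C5; the ring oxygen is inserted afterwards.
- **Forward:** amide A1, activated at the carbonyl, gives a keteniminium ion that adds to (Z)-but-2-ene A2. Hydrolysis gives cyclobutanone A3 with ring B trans to its neighbouring methyl and the methyls cis. Baeyer–Villiger oxidation gives lactone A4, whose carbonyl carbon is C5.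
- **Merits:** the cis-dimethyl relationship is copied from the alkene geometry and is not a matter of selectivity. Two ring C–C bonds form at once.
- **Weak points:** absolute control needs a chiral amine in place of the pyrrolidine of A1, or a resolution. The peracid must distinguish two secondary migrating carbons while facing an electron-rich arene. C5 must then be joined to aryllithium 9, the most valuable fragment, late, and hydride reduction of the hemiketal delivers the aryl cis to the C4 methyl, so an acid epimerisation is needed.
- **Comparison:** this road is better on the methyl/methyl relationship. The chosen plan sets against it a C5 configuration fixed before the ring exists and a ring A fragment that enters once, early.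

**Alternative 2:** thiocarbonyl ylide cycloaddition.
- **Cut:** the two ring-to-methyl C–C bonds.
- **Forward:** the ylide released from A6 by fluoride adds across the C=C bond of furanone A5 anti to the menthyloxy group, giving the cis-fused thiolane A7. Desulfurisation with Raney Ni gives the cis-dimethyl lactone acetal A8.
- **Merits:** the cis methyls are locked by the ring fusion, the absolute configuration comes from a crystalline auxiliary with no resolution loss, and no tin is used.
- **Weak points:** A8 carries neither aryl group. The acetal carbon and the carbonyl carbon must each be arylated separately, the second by organometallic addition and deoxygenation with the same cis/trans problem as in alternative 1. Desulfurisation must precede any benzyl ether or aryl halide. The sequence is longer.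
- **Comparison:** this road is better in stereochemical certainty and wastes nothing in a resolution. The chosen plan offers fewer operations after ring formation, since one aryl is already in place and only one arylation remains.

**Alternative 3:** biomimetic double quinone methide hydration.
- **Cut:** both ring C–O bonds.
- **Forward:** a high-potential quinone oxidises both para-hydroxybenzylic CH2 groups of dibenzylbutane A9 to quinone methides. Water adds to one and the resulting alcohol to the other, giving A10.
- **Merits:** it is by far the shortest way to the core, needs no protecting groups, and sets the aryl/methyl trans relationships under thermodynamic control.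
- **Weak points:** A9 is almost meso, since its two centres differ only through a distant bromine, so making it as one enantiomer is a hard problem of its own. Double oxidation of free phenols invites over-oxidation. The chiral side chain would then have to be built on the aryl bromide of A10 next to free phenols and the labile ring, leaving the hardest stereocentre to the end.
- **Comparison:** this road wins on step count for the ring. The chosen plan sets against it two well-defined asymmetric steps covering all five centres and a side chain finished before the sensitive oxolane is formed.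

Key step: step 8

Assumption: the descriptors encoded for the target, (2S,3S,4R,5R) in the ring and (R) in the side chain, are taken as the configuration to be made; the facial sense of the iridium catalyst in step 4 is inferred from the parent (E)-1,2-diphenylpropene.

## Route

Step 1
Reactants: 1 5-bromo-2-hydroxybenzaldehyde
Product: 2 2-(benzyloxy)-5-bromobenzaldehyde
Conditions: BnBr, K2CO3, DMF, rt
Reagents that add atoms: benzyl bromide, BrCc1ccccc1
Why: Williamson ether synthesis on an acidic ortho-formyl phenol; the benzyl ether survives the later organometallic, radical and Lewis-acid steps and is removed with the others at the end.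

Step 2
Reactants: 2 2-(benzyloxy)-5-bromobenzaldehyde
Product: 3 1-(benzyloxy)-4-bromo-2-ethynylbenzene
Conditions: dimethyl (1-diazo-2-oxopropyl)phosphonate, K2CO3, MeOH, rt
Reagents that add atoms: dimethyl (1-diazo-2-oxopropyl)phosphonate, CC(=O)C(=[N+]=[N-])P(=O)(OC)OC
Why: Seyferth–Gilbert homologation with the Ohira–Bestmann reagent turns a non-enolisable aryl aldehyde into the terminal alkyne under carbonate/methanol conditions that leave the aryl bromide and benzyl ether untouched.

Step 3
Reactants: 3 1-(benzyloxy)-4-bromo-2-ethynylbenzene; 4 1-(benzyloxy)-4-iodobenzene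
Product: 6 1-(benzyloxy)-2-[(1E)-1-(4-benzyloxyphenyl)prop-1-en-2-yl]-4-bromobenzene, via alkenylalane 5 (not isolated)
Conditions: Me3Al (2 equiv), Cp2ZrCl2 (0.25 equiv), CH2Cl2, 0 °C to rt; volatiles removed; then 4, ZnCl2 (1 equiv), Pd(PPh3)4 (5 mol %), THF, rt
Reagents that add atoms: trimethylaluminium, C[Al](C)C
Why: Zirconium-catalysed carboalumination adds methyl and aluminium syn across the alkyne (methyl to the aryl-bearing carbon) and so fixes the E geometry; the alkenylalane then undergoes Negishi coupling with retention, the aryl iodide adding to zerovalent palladium far faster than the aryl bromide.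

Step 4
Reactants: 6 1-(benzyloxy)-2-[(1E)-1-(4-benzyloxyphenyl)prop-1-en-2-yl]-4-bromobenzene
Product: 7 1-(benzyloxy)-2-[(2R)-1-(4-benzyloxyphenyl)propan-2-yl]-4-bromobenzene
Conditions: H2 (50 bar), [Ir(cod)((S)-tBu-PHOX)][B(3,5-(CF3)2C6H3)4] (1 mol %), CH2Cl2, rt
Reagents that add atoms: none
Why: Asymmetric hydrogenation of an unfunctionalised trisubstituted aryl alkene with a cationic iridium phosphinooxazoline complex ((S)-tBu-PHOX = (S)-4-tert-butyl-2-[2-(di-o-tolylphosphanyl)phenyl]-4,5-dihydro-1,3-oxazole), for which (E)-1,2-diarylpropenes are the standard substrates; the (S)-ligand is expected to deliver hydrogen to the face giving (R)-7 (the antipodal complex is used if the sense is reversed), and the homogeneous catalyst leaves benzyl ethers and the aryl bromide intact.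

Step 5
Reactants: 7 1-(benzyloxy)-2-[(2R)-1-(4-benzyloxyphenyl)propan-2-yl]-4-bromobenzene; 8 acrolein
Product: 10 (1RS)-1-{4-(benzyloxy)-3-[(2R)-1-(4-benzyloxyphenyl)propan-2-yl]phenyl}prop-2-en-1-ol, via aryllithium 9 (not isolated)
Conditions: n-BuLi, THF, −78 °C; then 8, −78 °C; H2O
Reagents that add atoms: none
Why: Bromine–lithium exchange at −78 °C outruns any deprotonation, and 1,2-addition of the aryllithium to acrolein gives the aryl vinyl carbinol; the carbinol centre forms without control and is resolved in step 6.

Step 6
Reactants: 10 (1RS)-1-{4-(benzyloxy)-3-[(2R)-1-(4-benzyloxyphenyl)propan-2-yl]phenyl}prop-2-en-1-ol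
Product: 11 (1R)-1-{4-(benzyloxy)-3-[(2R)-1-(4-benzyloxyphenyl)propan-2-yl]phenyl}prop-2-en-1-ol
Conditions: Ti(OiPr)4 (0.15 equiv), D-(−)-diisopropyl tartrate (0.2 equiv), t-BuOOH (0.6 equiv), 4 Å MS, CH2Cl2, −20 °C
Reagents that add atoms: none
Why: Sharpless kinetic resolution of a secondary allylic alcohol; with the D-tartrate the (S)-carbinol epimer is epoxidised fast and the (R)-epimer is recovered, the remote side-chain centre having no influence; running slightly past half conversion should secure high purity of 11.

Step 7
Reactants: 11 (1R)-1-{4-(benzyloxy)-3-[(2R)-1-(4-benzyloxyphenyl)propan-2-yl]phenyl}prop-2-en-1-ol; 12 ethyl 1-propenyl ether (E/Z mixture)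
Product: 13 1-(benzyloxy)-2-[(2R)-1-(4-benzyloxyphenyl)propan-2-yl]-4-[(1R)-1-(2-bromo-1-ethoxypropoxy)prop-2-en-1-yl]benzene (mixture at the acetal and bromide carbons)
Conditions: NBS, 12 (3 equiv), CH2Cl2, −40 to 0 °C; Et3N quench
Reagents that add atoms: N-bromosuccinimide, O=C1CCC(=O)N1Br
Why: Haloacetalisation: NBS brominates the enol ether at its β-carbon and alcohol 11 traps the resulting oxocarbenium ion; the carbinol centre is not touched, and the two new centres need no control because both are erased later.

Step 8
Reactants: 13 1-(benzyloxy)-2-[(2R)-1-(4-benzyloxyphenyl)propan-2-yl]-4-[(1R)-1-(2-bromo-1-ethoxypropoxy)prop-2-en-1-yl]benzene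
Product: 14 (2RS,3S,4R,5R)-5-{4-(benzyloxy)-3-[(2R)-1-(4-benzyloxyphenyl)propan-2-yl]phenyl}-2-ethoxy-3,4-dimethyloxolane
Conditions: Bu3SnH (1.3 equiv, slow addition), Et3B (0.3 equiv), air, toluene (0.01 M), −40 °C
Reagents that add atoms: none
Why: An ethyl radical from Et3B and oxygen starts the chain, Bu3Sn• abstracts bromine from 13 to give a planar secondary radical at C3, this adds to the internal vinyl carbon to form C3–C4, and the resulting primary radical takes hydrogen from Bu3SnH to become the C4 methyl and regenerate Bu3Sn•. The closest known reaction type is the Ueno–Stork haloacetal radical cyclisation to 2-alkoxytetrahydrofurans. The oxolane ring closes in the 5-exo-trig mode; 6-endo closure onto the terminal carbon is not expected to compete. C4 is controlled by the C5 carbinol centre: in the chair-like transition state the C5 aryl is pseudo-equatorial, which puts the vinyl CH2 (the future methyl) trans to it and gives (4R). C3 is set in the same transition state by the preference of a substituent on the radical carbon to end up cis to the new exocyclic carbon (the 1,5-cis preference of 1-substituted 5-hexenyl radicals), giving (3S); the bromide configuration is irrelevant because the radical is planar. The step needs cyclisation to beat direct reduction, secured by the low stannane concentration, and needs diastereoselection, helped by the low temperature that borane initiation allows. The acetal carbon stays a mixture and is erased in step 9, and no other radical acceptor is present since the aryl bromide was consumed in step 5.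

Step 9
Reactants: 14 (2RS,3S,4R,5R)-5-{4-(benzyloxy)-3-[(2R)-1-(4-benzyloxyphenyl)propan-2-yl]phenyl}-2-ethoxy-3,4-dimethyloxolane; 15 benzyl phenyl ether
Product: 16 (2S,3S,4R,5R)-5-{4-(benzyloxy)-3-[(2R)-1-(4-benzyloxyphenyl)propan-2-yl]phenyl}-2-[4-(benzyloxy)phenyl]-3,4-dimethyloxolane
Conditions: 15 (5 equiv), BF3·OEt2 (1.5 equiv), CH2Cl2, −78 to −30 °C
Reagents that add atoms: none
Why: Friedel–Crafts arylation of a cyclic oxocarbenium ion: BF3·OEt2 ionises the ethoxy acetal and the alkoxyarene attacks through its para carbon on the face opposite the two cis methyls, in the envelope that keeps the C4 methyl and C5 aryl pseudo-equatorial, so ring B enters trans to the C3 methyl and gives (2S); this is also the thermodynamically favoured arrangement should the benzylic ether equilibrate.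

Step 10
Reactants: 16 (2S,3S,4R,5R)-5-{4-(benzyloxy)-3-[(2R)-1-(4-benzyloxyphenyl)propan-2-yl]phenyl}-2-[4-(benzyloxy)phenyl]-3,4-dimethyloxolane
Product: 17 4-[(2S,3S,4R,5R)-5-{4-hydroxy-3-[(2R)-1-(4-hydroxyphenyl)propan-2-yl]phenyl}-3,4-dimethyloxolan-2-yl]phenol
Conditions: H2 (1 atm), Pd/C (10 %), EtOAc–MeOH, rt
Reagents that add atoms: none
Why: Hydrogenolysis of three aryl benzyl ethers under neutral conditions; O-benzyl aryl ethers cleave much faster than the two ring benzylic C–O bonds, so the reaction is stopped after three equivalents of hydrogen, and no stereocentre is affected.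

## Compound list

1 | 5-bromo-2-hydroxybenzaldehyde | O=Cc1cc(Br)ccc1O | starting material
2 | 2-(benzyloxy)-5-bromobenzaldehyde | O=Cc1cc(Br)ccc1OCc1ccccc1 | intermediate
3 | 1-(benzyloxy)-4-bromo-2-ethynylbenzene | C#Cc1cc(Br)ccc1OCc1ccccc1 | intermediate
4 | 1-(benzyloxy)-4-iodobenzene | Ic1ccc(OCc2ccccc2)cc1 | starting material
5 | [(1E)-2-(2-benzyloxy-5-bromophenyl)prop-1-en-1-yl]dimethylalumane | C[Al](C)/C=C(\C)c1cc(Br)ccc1OCc1ccccc1 | intermediate (not isolated)
6 | 1-(benzyloxy)-2-[(1E)-1-(4-benzyloxyphenyl)prop-1-en-2-yl]-4-bromobenzene | C/C(=C\c1ccc(OCc2ccccc2)cc1)c1cc(Br)ccc1OCc1ccccc1 | intermediate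
7 | 1-(benzyloxy)-2-[(2R)-1-(4-benzyloxyphenyl)propan-2-yl]-4-bromobenzene | Brc1ccc(OCc2ccccc2)c([C@H](C)Cc2ccc(OCc3ccccc3)cc2)c1 | intermediate
8 | acrolein (prop-2-enal) | C=CC=O | starting material
9 | {4-(benzyloxy)-3-[(2R)-1-(4-benzyloxyphenyl)propan-2-yl]phenyl}lithium | [Li]c1ccc(OCc2ccccc2)c([C@H](C)Cc2ccc(OCc3ccccc3)cc2)c1 | intermediate (not isolated)
10 | (1RS)-1-{4-(benzyloxy)-3-[(2R)-1-(4-benzyloxyphenyl)propan-2-yl]phenyl}prop-2-en-1-ol | OC(C=C)c1ccc(OCc2ccccc2)c([C@H](C)Cc2ccc(OCc3ccccc3)cc2)c1 | intermediate
11 | (1R)-1-{4-(benzyloxy)-3-[(2R)-1-(4-benzyloxyphenyl)propan-2-yl]phenyl}prop-2-en-1-ol | O[C@H](C=C)c1ccc(OCc2ccccc2)c([C@H](C)Cc2ccc(OCc3ccccc3)cc2)c1 | intermediate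
12 | ethyl 1-propenyl ether (E/Z mixture) | CC=COCC | starting material
13 | 1-(benzyloxy)-2-[(2R)-1-(4-benzyloxyphenyl)propan-2-yl]-4-[(1R)-1-(2-bromo-1-ethoxypropoxy)prop-2-en-1-yl]benzene (mixture at acetal and bromide carbons) | CCOC(C(C)Br)O[C@H](C=C)c1ccc(OCc2ccccc2)c([C@H](C)Cc2ccc(OCc3ccccc3)cc2)c1 | intermediate
14 | (2RS,3S,4R,5R)-5-{4-(benzyloxy)-3-[(2R)-1-(4-benzyloxyphenyl)propan-2-yl]phenyl}-2-ethoxy-3,4-dimethyloxolane | C[C@@H]1[C@H](C)C(OCC)O[C@H]1c1ccc(OCc2ccccc2)c([C@H](C)Cc2ccc(OCc3ccccc3)cc2)c1 | intermediate
15 | benzyl phenyl ether | c1ccc(OCc2ccccc2)cc1 | starting material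
16 | (2S,3S,4R,5R)-5-{4-(benzyloxy)-3-[(2R)-1-(4-benzyloxyphenyl)propan-2-yl]phenyl}-2-[4-(benzyloxy)phenyl]-3,4-dimethyloxolane | C[C@@H]1[C@H](C)[C@@H](c2ccc(OCc3ccccc3)cc2)O[C@H]1c1ccc(OCc2ccccc2)c([C@H](C)Cc2ccc(OCc3ccccc3)cc2)c1 | intermediate
17 | 4-[(2S,3S,4R,5R)-5-{4-hydroxy-3-[(2R)-1-(4-hydroxyphenyl)propan-2-yl]phenyl}-3,4-dimethyloxolan-2-yl]phenol | C[C@@H]1[C@H](C)[C@@H](c2ccc(O)cc2)O[C@H]1c1ccc(O)c([C@H](C)Cc2ccc(O)cc2)c1 | target

## Step count and risks

Total: 10 steps. Longest linear sequence: 10 steps (1 to 17); compounds 4, 8, 12 and 15 enter as purchased building blocks.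

**Step 8 (key step).**
- **Risk:** incomplete diastereoselection at C3. The cis preference of a substituted radical carbon is modest, and the two acetal epimers of 13 may cyclise with different selectivity. Premature reduction of the radical before ring closure is the second risk.
- **Fallback (from 14 back to 14):** C3 is corrected through a lactone enolate.
  - The isomer mixture of 14 is oxidised at the acetal carbon (mCPBA, BF3·OEt2, CH2Cl2, 0 °C) to (3RS,4R,5R)-5-{4-(benzyloxy)-3-[(2R)-1-(4-benzyloxyphenyl)propan-2-yl]phenyl}-3,4-dimethyloxolan-2-one F1.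
  - Deprotonation with LiN(iPr)2 at −78 °C and quenching with a bulky proton donor (2,6-di-tert-butyl-4-methylphenol) should deliver the proton anti to the C4 methyl and give the cis lactone, the (3S,4R,5R) isomer of that oxolan-2-one F2.
  - Reduction with i-Bu2AlH at −78 °C gives the lactol (2RS,3S,4R,5R)-5-{4-(benzyloxy)-3-[(2R)-1-(4-benzyloxyphenyl)propan-2-yl]phenyl}-3,4-dimethyloxolan-2-ol F3.
  - Ethanol with pyridinium p-toluenesulfonate returns 14, enriched in the 3,4-cis series, for step 9.

**Step 4.**
- **Risk:** slow or poorly face-selective hydrogenation, because the ortho-benzyloxy group twists ring A out of the alkene plane and crowds the metal.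
- **Fallback (from alkyne 3 to 7):** the centre is set by auxiliary-controlled enolate methylation.
  - Hydroboration of 3 with dicyclohexylborane and oxidative work-up (NaBO3) gives [2-(benzyloxy)-5-bromophenyl]acetaldehyde F4.
  - Pinnick oxidation (NaClO2) gives [2-(benzyloxy)-5-bromophenyl]acetic acid F5.
  - Coupling to (S)-4-benzyl-1,3-oxazolidin-2-one (pivaloyl chloride, Et3N, LiCl) gives (4S)-4-benzyl-3-{[2-(benzyloxy)-5-bromophenyl]acetyl}-1,3-oxazolidin-2-one F6.
  - Evans alkylation (NaN(SiMe3)2, MeI, −78 °C), with methyl iodide entering anti to the benzyl group of the Z-enolate, gives (4S)-4-benzyl-3-{(2S)-2-[2-(benzyloxy)-5-bromophenyl]propanoyl}-1,3-oxazolidin-2-one F7.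
  - LiBH4 removes the auxiliary and gives (2S)-2-[2-(benzyloxy)-5-bromophenyl]propan-1-ol F8.
  - Tosylation gives (2S)-2-[2-(benzyloxy)-5-bromophenyl]propyl 4-methylbenzenesulfonate F9.
  - Coupling with [4-(benzyloxy)phenyl]magnesium iodide F10 (from 4 and Mg) under Li2CuCl4 catalysis gives 7. The descriptor changes from S to R only because the substituent priorities change.

**Step 6.**
- **Risk:** ionisation or allylic transposition of the electron-rich benzylic allylic alcohol on the Lewis-acidic titanium, and slow epoxidation of a monosubstituted alkene that lowers the rate difference between the epimers.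
- **Fallback (from 10 to 11):** enzymatic acylation with immobilised Candida antarctica lipase B and vinyl acetate in tert-butyl methyl ether should acetylate the (R)-carbinol epimer selectively (aryl as the large, vinyl as the medium substituent). This gives (1R)-1-{4-(benzyloxy)-3-[(2R)-1-(4-benzyloxyphenyl)propan-2-yl]phenyl}prop-2-en-1-yl acetate F11, separable from the unreacted (S)-alcohol. Methanolysis (K2CO3, MeOH) gives 11.

**Step 9.**
- **Risk:** competing attack through the ortho carbon of 15, and acid-induced ionisation of the benzylic C5–O bond or loss of the C3 proton from the oxocarbenium ion, either of which would erode configuration.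
- **Fallback (from 14 to 16):** exchange of the ethoxy group with benzenesulfinic acid and CaCl2 in CH2Cl2 gives (2RS,3S,4R,5R)-5-{4-(benzyloxy)-3-[(2R)-1-(4-benzyloxyphenyl)propan-2-yl]phenyl}-3,4-dimethyl-2-(phenylsulfonyl)oxolane F12. The Grignard reagent F10 with ZnBr2 in THF then replaces the sulfonyl group by ring B. The point of attachment is fixed by the carbon–metal bond, and the aryl should again enter trans to the C3 methyl.

## Further compounds

F1 | step 8 | (3RS,4R,5R)-5-{4-(benzyloxy)-3-[(2R)-1-(4-benzyloxyphenyl)propan-2-yl]phenyl}-3,4-dimethyloxolan-2-one | C[C@@H]1C(C)C(=O)O[C@H]1c1ccc(OCc2ccccc2)c([C@H](C)Cc2ccc(OCc3ccccc3)cc2)c1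
F2 | step 8 | (3S,4R,5R)-5-{4-(benzyloxy)-3-[(2R)-1-(4-benzyloxyphenyl)propan-2-yl]phenyl}-3,4-dimethyloxolan-2-one | C[C@@H]1[C@H](C)C(=O)O[C@H]1c1ccc(OCc2ccccc2)c([C@H](C)Cc2ccc(OCc3ccccc3)cc2)c1
F3 | step 8 | (2RS,3S,4R,5R)-5-{4-(benzyloxy)-3-[(2R)-1-(4-benzyloxyphenyl)propan-2-yl]phenyl}-3,4-dimethyloxolan-2-ol | C[C@@H]1[C@H](C)C(O)O[C@H]1c1ccc(OCc2ccccc2)c([C@H](C)Cc2ccc(OCc3ccccc3)cc2)c1
F4 | step 4 | [2-(benzyloxy)-5-bromophenyl]acetaldehyde | O=CCc1cc(Br)ccc1OCc1ccccc1
F5 | step 4 | [2-(benzyloxy)-5-bromophenyl]acetic acid | OC(=O)Cc1cc(Br)ccc1OCc1ccccc1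
F6 | step 4 | (4S)-4-benzyl-3-{[2-(benzyloxy)-5-bromophenyl]acetyl}-1,3-oxazolidin-2-one | O=C(Cc1cc(Br)ccc1OCc1ccccc1)N1[C@@H](Cc2ccccc2)COC1=O
F7 | step 4 | (4S)-4-benzyl-3-{(2S)-2-[2-(benzyloxy)-5-bromophenyl]propanoyl}-1,3-oxazolidin-2-one | C[C@H](C(=O)N1[C@@H](Cc2ccccc2)COC1=O)c1cc(Br)ccc1OCc1ccccc1
F8 | step 4 | (2S)-2-[2-(benzyloxy)-5-bromophenyl]propan-1-ol | C[C@H](CO)c1cc(Br)ccc1OCc1ccccc1
F9 | step 4 | (2S)-2-[2-(benzyloxy)-5-bromophenyl]propyl 4-methylbenzenesulfonate | C[C@H](COS(=O)(=O)c1ccc(C)cc1)c1cc(Br)ccc1OCc1ccccc1
F10 | step 4 | [4-(benzyloxy)phenyl]magnesium iodide | I[Mg]c1ccc(OCc2ccccc2)cc1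
F11 | step 6 | (1R)-1-{4-(benzyloxy)-3-[(2R)-1-(4-benzyloxyphenyl)propan-2-yl]phenyl}prop-2-en-1-yl acetate | CC(=O)O[C@H](C=C)c1ccc(OCc2ccccc2)c([C@H](C)Cc2ccc(OCc3ccccc3)cc2)c1
F12 | step 9 | (2RS,3S,4R,5R)-5-{4-(benzyloxy)-3-[(2R)-1-(4-benzyloxyphenyl)propan-2-yl]phenyl}-3,4-dimethyl-2-(phenylsulfonyl)oxolane | C[C@@H]1[C@H](C)C(S(=O)(=O)c2ccccc2)O[C@H]1c1ccc(OCc2ccccc2)c([C@H](C)Cc2ccc(OCc3ccccc3)cc2)c1
A1 | alternative 1 | 2-[4-(benzyloxy)phenyl]-1-(pyrrolidin-1-yl)ethan-1-one | O=C(Cc1ccc(OCc2ccccc2)cc1)N1CCCC1
A2 | alternative 1 | (Z)-but-2-ene | C/C=C\C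
A3 | alternative 1 | (2S,3S,4R)-2-[4-(benzyloxy)phenyl]-3,4-dimethylcyclobutan-1-one | C[C@@H]1[C@H](C)[C@@H](c2ccc(OCc3ccccc3)cc2)C1=O
A4 | alternative 1 | (3R,4S,5S)-5-[4-(benzyloxy)phenyl]-3,4-dimethyloxolan-2-one | C[C@@H]1[C@H](C)[C@@H](c2ccc(OCc3ccccc3)cc2)OC1=O
A5 | alternative 2 | (5R)-5-{[(1R,2S,5R)-5-methyl-2-(propan-2-yl)cyclohexyl]oxy}furan-2(5H)-one | O=C1C=C[C@H](O[C@@H]2C[C@H](C)CC[C@H]2C(C)C)O1
A6 | alternative 2 | chloromethyl (trimethylsilyl)methyl sulfide | ClCSC[Si](C)(C)C
A7 | alternative 2 | cis-fused 4-[(1R,2S,5R)-menthyloxy]tetrahydro-1H-thieno[3,4-c]furan-1-one, menthyloxy anti to the thiolane ring | S1C[C@@H]2[C@H](C1)C(=O)O[C@H]2O[C@@H]3C[C@H](C)CC[C@H]3C(C)C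
A8 | alternative 2 | cis-3,4-dimethyl-5-[(1R,2S,5R)-menthyloxy]oxolan-2-one, menthyloxy trans to the neighbouring methyl | C[C@@H]1[C@H](C)C(=O)O[C@H]1O[C@@H]2C[C@H](C)CC[C@H]2C(C)C
A9 | alternative 3 | 2-bromo-4-[(2S,3R)-4-(4-hydroxyphenyl)-2,3-dimethylbutyl]phenol | C[C@@H](Cc1ccc(O)c(Br)c1)[C@H](C)Cc1ccc(O)cc1
A10 | alternative 3 | 2-bromo-4-[(2R,3R,4S,5S)-5-(4-hydroxyphenyl)-3,4-dimethyloxolan-2-yl]phenol | C[C@@H]1[C@H](C)[C@@H](c2ccc(O)cc2)O[C@H]1c1ccc(O)c(Br)c1
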